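**Plan**
- Retrosynthesis: once the phenol protecting groups are off, the furan is cut at three bonds at once, O1–C2, C3–C3a and C3–C1'. C2=C3 of the benzofuran is a masked alkyne lying between phenol oxygen O1, arene carbon C3a and ring B carbon C1', so the core maps onto an o-iodophenol (ring A), methyl pent-4-ynoate (C2, C3 and the ester chain) and an aryl iodide (ring B).
- Forward: ring A iodophenol 3 comes from orcinol by iodination and silylation of the hydroxyl remote from iodine. Ring B iodide 11 comes from 3,5-dimethoxy-4-methylbenzoic acid by ortho-methylation, Curtius degradation and iododediazoniation.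
- The furan, the only ring made, closes in the one-pot union of 3, 12 and 11; desilylation and demethylation finish the route.
- Stereochemistry: the target has no stereocentre, so none has to be set.

Key step: step 6

Assumption: the C3–C1' biaryl axis, with a single ortho substituent on ring B, is taken as configurationally mobile, so no element of stereocontrol is planned.

**Step 1**
Reactants: 1 orcinol (5-methylbenzene-1,3-diol)
Product: 2 4-iodo-5-methylbenzene-1,3-diol
Conditions: NIS (1.0 equiv), MeCN, −20 → 0 °C, dark
Reagents that add atoms: N-iodosuccinimide, O=C1CCC(=O)N1I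
Why: Electrophilic aromatic iodination of a resorcinol under non-basic conditions should go to the position ortho to one hydroxyl and para to the other (C4, equivalent to C6 in orcinol) rather than between the hydroxyls, and one equivalent of NIS at low temperature should limit di-iodination.

**Step 2**
Reactants: 2 4-iodo-5-methylbenzene-1,3-diol
Product: 3 2-iodo-3-methyl-5-(triisopropylsilyloxy)phenol
Conditions: TIPSCl (1.0 equiv), imidazole (2 equiv), CH2Cl2, 0 °C
Reagents that add atoms: triisopropylsilyl chloride, CC(C)[Si](Cl)(C(C)C)C(C)C
Why: Imidazole-mediated silylation with the bulky TIPSCl should take the hydroxyl para to iodine, which has two free ortho positions, in preference to the hydroxyl flanked by iodine, which is hindered and less nucleophilic, as in the selective mono-protection of 4-haloresorcinols.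

**Step 3**
Reactants: 4 3,5-dimethoxy-4-methylbenzoic acid
Product: 6 3,5-dimethoxy-2,4-dimethylbenzoic acid, via ring-lithiated lithium carboxylate 5 (not isolated)
Conditions: s-BuLi (2.2 equiv), TMEDA (2.2 equiv), THF, −78 °C; MeI (3 equiv), −78 °C → rt; then 2 M aq. HCl
Reagents that add atoms: iodomethane, CI
Why: Carboxylate-directed ortho-lithiation of the unprotected benzoic acid (directed ortho-metalation) should occur at the position flanked by CO2Li and OMe, the only kind of free ring position, and the aryllithium is then methylated by MeI; the low temperature keeps s-BuLi from adding to the carboxylate and disfavours deprotonation of the 4-methyl group.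

**Step 4**
Reactants: 6 3,5-dimethoxy-2,4-dimethylbenzoic acid
Product: 9 3,5-dimethoxy-2,4-dimethylaniline, via acyl azide 7 (not isolated), via aryl isocyanate 8 (not isolated)
Conditions: DPPA (1.1 equiv), Et3N (1.2 equiv), PhMe, rt → 90 °C; then 4 M aq. HCl, dioxane, 90 °C; aq. NaOH work-up
Reagents that add atoms: diphenylphosphoryl azide, [N-]=[N+]=NP(=O)(Oc1ccccc1)Oc1ccccc1
Why: Curtius rearrangement, in which DPPA converts the acid to the acyl azide, loss of N2 on heating moves the aryl group to nitrogen to give the isocyanate, and acidic hydrolysis with decarboxylation should give the aniline as its salt so that urea formation is held back; the methyl ethers are inert.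

**Step 5**
Reactants: 9 3,5-dimethoxy-2,4-dimethylaniline
Product: 11 1-iodo-3,5-dimethoxy-2,4-dimethylbenzene, via arenediazonium chloride 10 (not isolated)
Conditions: NaNO2 (1.2 equiv), 3 M aq. HCl, MeCN, 0 °C; then KI (2.5 equiv), H2O, 0 °C → rt; Na2S2O3 wash
Reagents that add atoms: potassium iodide, [K+].[I-]
Why: Diazotisation followed by iododediazoniation with iodide (Sandmeyer-type, no copper salt needed) replaces NH2 by iodine at the same carbon, and the strongly acidic medium keeps unreacted aniline protonated so that azo coupling at its electron-rich free ring position is held back.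

**Step 6**
Reactants: 3 2-iodo-3-methyl-5-(triisopropylsilyloxy)phenol; 12 methyl pent-4-ynoate; 11 1-iodo-3,5-dimethoxy-2,4-dimethylbenzene
Product: 14 methyl 3-[3-(3,5-dimethoxy-2,4-dimethylphenyl)-4-methyl-6-(triisopropylsilyloxy)-1-benzofuran-2-yl]propanoate, via 2-alkynylphenol 13 (not isolated)
Conditions: 3 (1.0 equiv), 12 (1.15 equiv), PdCl2(PPh3)2 (5 mol%), CuI (3 mol%), degassed Et3N/THF, rt → 40 °C until 3 is consumed; then 11 (1.5 equiv) in MeCN, 100 °C (sealed tube or microwave)
Reagents that add atoms: none
Why: Zerovalent palladium formed from PdCl2(PPh3)2 inserts into the C–I bond of 3 and the copper acetylide made from 12, CuI and Et3N transfers the alkyne, so that Sonogashira coupling forms C3–C3a and gives the 2-alkynylphenol 13 in the flask. When 11 is then added, its oxidative addition gives an arylpalladium iodide (divalent palladium) that binds the alkyne of 13, the phenol oxygen attacks the activated triple bond anti to the metal, and reductive elimination from the benzofuran-3-yl(aryl)palladium species forms C3–C1' and returns zerovalent palladium. The closest known reaction type is the one-pot Sonogashira coupling and arylative cyclisation of 2-iodophenols, terminal alkynes and aryl iodides to 2,3-disubstituted benzofurans. The furan is the only ring closed and it closes in the 5-endo-dig mode through the O1–C2 bond; no stereocentre arises. The selectivity needed is arylative closure in preference to plain cycloisomerisation of 13 to the 3-unsubstituted benzofuran and to coupling of 11 with leftover alkyne, which is served by holding the first stage at 40 °C or below with Et3N as the only base, by using little excess of 12 and by adding 11 in MeCN only once 3 is gone. In the substrates, the alkyne carbon that carries the chain can only become C2, the methoxy groups of 11 lie meta to the C–I carbon and so do not make the arylpalladium species electron-rich by resonance, its single ortho methyl group is tolerated in the reductive elimination, and the TIPS ether and the methyl ester are inert to Et3N.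

**Step 7**
Reactants: 14 methyl 3-[3-(3,5-dimethoxy-2,4-dimethylphenyl)-4-methyl-6-(triisopropylsilyloxy)-1-benzofuran-2-yl]propanoate
Product: 15 methyl 3-[3-(3,5-dimethoxy-2,4-dimethylphenyl)-6-hydroxy-4-methyl-1-benzofuran-2-yl]propanoate
Conditions: TBAF (1.1 equiv), AcOH (1.1 equiv), THF, 0 °C
Reagents that add atoms: none
Why: Fluoride-mediated cleavage of the aryl silyl ether is driven by the Si–F bond, and buffering with AcOH keeps the medium from turning basic so that the methyl ester survives while the methyl ethers are untouched.

**Step 8**
Reactants: 15 methyl 3-[3-(3,5-dimethoxy-2,4-dimethylphenyl)-6-hydroxy-4-methyl-1-benzofuran-2-yl]propanoate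
Product: 16 talarominine A, methyl 3-[3-(3,5-dihydroxy-2,4-dimethylphenyl)-6-hydroxy-4-methyl-1-benzofuran-2-yl]propanoate
Conditions: BBr3 (6 equiv), CH2Cl2, −78 → 0 °C; then MeOH, 0 °C → rt
Reagents that add atoms: none
Why: Lewis-acid cleavage of aryl methyl ethers (BBr3 demethylation) proceeds by bromide attack on the O-methyl groups of the boron-complexed ethers, which at 0 °C or below should be faster than ester cleavage, and the methanol quench frees the phenols while the HBr/MeOH formed would re-esterify any acid that had arisen.

**Compound list**
1 | orcinol (5-methylbenzene-1,3-diol) | Cc1cc(O)cc(O)c1 | starting material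
2 | 4-iodo-5-methylbenzene-1,3-diol | Cc1cc(O)cc(O)c1I | intermediate
3 | 2-iodo-3-methyl-5-(triisopropylsilyloxy)phenol | Cc1cc(O[Si](C(C)C)(C(C)C)C(C)C)cc(O)c1I | intermediate
4 | 3,5-dimethoxy-4-methylbenzoic acid | COc1cc(C(=O)O)cc(OC)c1C | starting material
5 | lithium 2-lithio-3,5-dimethoxy-4-methylbenzoate | COc1cc(C(=O)O[Li])c([Li])c(OC)c1C | intermediate
6 | 3,5-dimethoxy-2,4-dimethylbenzoic acid | COc1cc(C(=O)O)c(C)c(OC)c1C | intermediate
7 | 3,5-dimethoxy-2,4-dimethylbenzoyl azide | COc1cc(C(=O)N=[N+]=[N-])c(C)c(OC)c1C | intermediate
8 | 1-isocyanato-3,5-dimethoxy-2,4-dimethylbenzene | COc1cc(N=C=O)c(C)c(OC)c1C | intermediate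
9 | 3,5-dimethoxy-2,4-dimethylaniline | COc1cc(N)c(C)c(OC)c1C | intermediate
10 | 3,5-dimethoxy-2,4-dimethylbenzenediazonium chloride | COc1cc([N+]#N)c(C)c(OC)c1C.[Cl-] | intermediate
11 | 1-iodo-3,5-dimethoxy-2,4-dimethylbenzene | COc1cc(I)c(C)c(OC)c1C | intermediate
12 | methyl pent-4-ynoate | COC(=O)CCC#C | starting material
13 | methyl 5-[2-hydroxy-6-methyl-4-(triisopropylsilyloxy)phenyl]pent-4-ynoate | COC(=O)CCC#Cc1c(C)cc(O[Si](C(C)C)(C(C)C)C(C)C)cc1O | intermediate
14 | methyl 3-[3-(3,5-dimethoxy-2,4-dimethylphenyl)-4-methyl-6-(triisopropylsilyloxy)-1-benzofuran-2-yl]propanoate | COC(=O)CCc1oc2cc(O[Si](C(C)C)(C(C)C)C(C)C)cc(C)c2c1-c1cc(OC)c(C)c(OC)c1C | intermediate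
15 | methyl 3-[3-(3,5-dimethoxy-2,4-dimethylphenyl)-6-hydroxy-4-methyl-1-benzofuran-2-yl]propanoate | COC(=O)CCc1oc2cc(O)cc(C)c2c1-c1cc(OC)c(C)c(OC)c1C | intermediate
16 | talarominine A | COC(=O)CCc1oc2cc(O)cc(C)c2c1-c1cc(O)c(C)c(O)c1C | target

**Step count**
Total steps: 8. Longest linear sequence: 6 steps (steps 3, 4, 5, 6, 7, 8 from acid 4); the ring A arm (steps 1, 2) joins at step 6.

**Steps most likely to fail**

Step 6. The hindered arylpalladium species may engage the alkyne of 13 too slowly, so that copper- or base-promoted cycloisomerisation to the 3-unsubstituted benzofuran, or coupling of 11 with residual alkyne, takes over. The fallback sets out from 3, 12 and 11 and forms the same three bonds in separate operations. Sonogashira coupling of 3 with 12 alone (PdCl2(PPh3)2, CuI, Et3N, rt) would give 13, now isolated. Iodocyclisation of 13 (I2, NaHCO3, MeCN, rt) should give methyl 3-[3-iodo-4-methyl-6-(triisopropylsilyloxy)-1-benzofuran-2-yl]propanoate F1. In parallel, Miyaura borylation of 11 (B2pin2, PdCl2(dppf), KOAc, dioxane, 90 °C) should give 2-(3,5-dimethoxy-2,4-dimethylphenyl)-4,4,5,5-tetramethyl-1,3,2-dioxaborolane F2. Suzuki–Miyaura coupling of F1 with F2 (Pd(OAc)2, SPhos, K3PO4, toluene, 100 °C) comes back to the route at 14.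

Step 1. Iodination may not discriminate cleanly between C4 and the position between the two hydroxyls, and the activated ring may take up a second iodine. The fallback sets out from 1 and fixes the regiochemistry on the dimethyl ether. Methylation of 1 (Me2SO4, K2CO3, acetone, reflux) gives 1,3-dimethoxy-5-methylbenzene F3, which is also commercial. Iodination with NIS in MeCN, which on this ether goes ortho to the methyl group and para to a methoxy group, should give 2-iodo-1,5-dimethoxy-3-methylbenzene F4. Demethylation with BBr3 (CH2Cl2, −78 → 0 °C) comes back to the route at 2.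

Step 3. Deprotonation of the 4-methyl group para to the carboxylate, incomplete ring lithiation or addition of s-BuLi to the carboxylate may erode the methylation. The fallback sets out from 4 and replaces the lithiation by halogenation and cross-coupling. Fischer esterification of 4 (MeOH, H2SO4, reflux) gives methyl 3,5-dimethoxy-4-methylbenzoate F5. Bromination (NBS, MeCN, rt) at the only free ring position type should give methyl 2-bromo-3,5-dimethoxy-4-methylbenzoate F6. Suzuki–Miyaura methylation (trimethylboroxine, PdCl2(dppf), K2CO3, dioxane, 100 °C) should give methyl 3,5-dimethoxy-2,4-dimethylbenzoate F7. Saponification (LiOH, THF/H2O, then aq. HCl) comes back to the route at 6.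

**Further compounds**
F1 | step 6 | methyl 3-[3-iodo-4-methyl-6-(triisopropylsilyloxy)-1-benzofuran-2-yl]propanoate | COC(=O)CCc1oc2cc(O[Si](C(C)C)(C(C)C)C(C)C)cc(C)c2c1I
F2 | step 6 | 2-(3,5-dimethoxy-2,4-dimethylphenyl)-4,4,5,5-tetramethyl-1,3,2-dioxaborolane | COc1cc(B2OC(C)(C)C(C)(C)O2)c(C)c(OC)c1C
F3 | step 1 | 1,3-dimethoxy-5-methylbenzene | COc1cc(C)cc(OC)c1
F4 | step 1 | 2-iodo-1,5-dimethoxy-3-methylbenzene | COc1cc(C)c(I)c(OC)c1
F5 | step 3 | methyl 3,5-dimethoxy-4-methylbenzoate | COC(=O)c1cc(OC)c(C)c(OC)c1
F6 | step 3 | methyl 2-bromo-3,5-dimethoxy-4-methylbenzoate | COC(=O)c1cc(OC)c(C)c(OC)c1Br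
F7 | step 3 | methyl 3,5-dimethoxy-2,4-dimethylbenzoate | COC(=O)c1cc(OC)c(C)c(OC)c1C
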